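Everything rests on breaking the oxepane bond between the ring oxygen and its CMe2 carbon. The CMe2 carbon, the neighbouring CH and the oxygen of the acetate on that CH are read as one trisubstituted (R)-epoxide, and the ring oxygen as the equatorial hydroxyl on the CH–O carbon of the cyclohexane (ring B). One acid-catalysed 7-endo opening at the tertiary carbon then closes the last ring and frees the secondary alcohol that is acetylated. The precursor is a seco-compound carrying ring B, the epoxidised homoprenyl chain on its quaternary carbon and the finished hydroazulenone, assembled by Stork–Danheiser union of a geraniol-derived cyclohexylethyllithium with a linalool-derived bicyclic vinylogous ester.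

Key step: step 23

Remark: (S)-(+)-linalool is taken as commercially available in high enantiomeric purity; its carbinol centre is the only source of absolute configuration in the hydroazulene fragment.

**Hydroazulene fragment**

Step 1
Reactants: 1 (S)-(+)-linalool
Product: 2 (1S)-1-methylcyclopent-2-en-1-ol
Conditions: second-generation Grubbs catalyst (0.5 mol%), CH2Cl2, 40 °C
Reagents that add atoms: none
Why: Ring-closing metathesis of the 1,6-diene expels 2-methylpropene and does not touch the tertiary carbinol stereocentre.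

Step 2
Reactants: 2 (1S)-1-methylcyclopent-2-en-1-ol
Product: 3 (1S)-1-methylcyclopent-2-en-1-yl 2-methylpropanoate
Conditions: n-BuLi, THF, −78 °C; then i-PrCOCl, −78 to 0 °C
Reagents that add atoms: 2-methylpropanoyl chloride, CC(C)C(=O)Cl
Why: O-acylation of the lithium alkoxide by an acid chloride (addition–elimination) should give the tertiary allylic ester without ionising the C–O bond.

Step 3
Reactants: 3 allylic isobutyrate
Product: 6 2-methyl-2-[(1R)-3-methylcyclopent-2-en-1-yl]propanoic acid, via silyl ketene acetal 4 (not isolated), via trimethylsilyl ester 5 (not isolated)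
Conditions: LDA, TMSCl, THF, −78 °C, then 60 °C; then 1 N HCl
Reagents that add atoms: none
Why: Ireland–Claisen rearrangement; the suprafacial [3,3] shift forms the new C–C bond on the ring face that carried the oxygen, so the carbinol chirality is relayed to the new ring stereocentre (R) while the quaternary CMe2 carbon is built.

Step 4
Reactants: 6 carboxylic acid
Product: 7 2-methyl-2-[(1R)-3-methylcyclopent-2-en-1-yl]pentan-3-one
Conditions: EtLi (2.2 equiv), Et2O, 0 °C to rt; aq. NH4Cl
Reagents that add atoms: ethyllithium, [Li]CC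
Why: Ketone synthesis from a carboxylic acid with two equivalents of organolithium; the dilithio gem-diolate collapses only on work-up, so no tertiary alcohol should form.

Step 5
Reactants: 7 ethyl ketone
Product: 9 (4R)-2-methyl-4-(2-methyl-3-oxopentan-2-yl)cyclopent-2-en-1-one, via trans-allylic alcohol 8 (not isolated)
Conditions: SeO2 (0.5 equiv), t-BuOOH, CH2Cl2, rt; then Dess–Martin periodinane, NaHCO3, rt
Reagents that add atoms: selenium dioxide, O=[Se]=O; tert-butyl hydroperoxide, CC(C)(C)OO
Why: Selenium dioxide allylic oxidation (ene reaction then [2,3] shift) should attack the ring CH2 next to the methyl-bearing alkene carbon, and Dess–Martin oxidation erases the carbinol configuration.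

Step 6
Reactants: 9 cyclopentenone
Product: 10 2-[(1R,4S)-4-hydroxy-3-methylcyclopent-2-en-1-yl]-2-methylpentan-3-one
Conditions: NaBH4, CeCl3·7H2O, MeOH, −78 °C
Reagents that add atoms: none
Why: Luche 1,2-reduction; hydride should add anti to the bulky C-4 substituent to give the cis allylic alcohol, and the hindered saturated ketone should survive at −78 °C.

Step 7
Reactants: 10 cis-allylic alcohol
Product: 12 ethyl 2-[(1R,5R)-2-methyl-5-(2-methyl-3-oxopentan-2-yl)cyclopent-2-en-1-yl]acetate, via mixed ketene acetal 11 (not isolated)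
Conditions: MeC(OEt)3, EtCO2H (cat.), 140 °C
Reagents that add atoms: triethyl orthoacetate, CCOC(C)(OCC)OCC
Why: Johnson–Claisen rearrangement; the ketene acetal on the cis oxygen delivers the acetate unit suprafacially, so the new CH2CO2Et is cis to the neighbouring side chain (the later cis ring fusion).

Step 8
Reactants: 12 cyclopentenyl acetate
Product: 13 ethyl 2-[(1R,2R,5R)-2-hydroxy-2-methyl-5-(2-methyl-3-oxopentan-2-yl)cyclopentyl]acetate
Conditions: Mn(dpm)3 (10 mol%), PhSiH3, O2 (1 atm), i-PrOH, 0 °C to rt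
Reagents that add atoms: dioxygen, O=O
Why: Mukaiyama hydration (hydrogen-atom transfer, Markovnikov); O2 should trap the tertiary radical on the face anti to the two cis side chains, placing OH trans and methyl cis to them.

Step 9
Reactants: 13 hydroxy keto ester
Product: 14 (1R,3aR,8aR)-1-hydroxy-1,4,4,6-tetramethyl-2,3,3a,4,8,8a-hexahydroazulene-5,7(1H,6H)-dione
Conditions: KOt-Bu (3.2 equiv), THF, 0 °C to rt; then AcOH
Reagents that add atoms: none
Why: Intramolecular Claisen (Dieckmann-type) condensation; the ketone can enolise only on its ethyl side, its only acyl acceptor is the ester (seven-membered ring), and deprotonation of the 2-methyl-1,3-dione drives the closure.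

Step 10
Reactants: 14 bicyclic 1,3-dione
Product: 15 (1R,3aR,8aR)-1-hydroxy-7-methoxy-1,4,4,6-tetramethyl-2,3,3a,4,8,8a-hexahydroazulen-5(1H)-one
Conditions: MeOH, TsOH (cat.), 4 Å molecular sieves, rt
Reagents that add atoms: methanol, CO
Why: Acid-catalysed enol etherification of a 1,3-diketone (vinylogous ester formation) should occur at the less hindered carbonyl, leaving the carbonyl next to the CMe2 carbon free.

Step 11
Reactants: 15 vinylogous ester
Product: 16 triethylsilyl ether of 15
Conditions: Et3SiOTf, 2,6-lutidine, CH2Cl2, −78 to 0 °C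
Reagents that add atoms: triethylsilyl trifluoromethanesulfonate, CC[Si](CC)(CC)OS(=O)(=O)C(F)(F)F
Why: Silylation of the tertiary alcohol with a silyl triflate masks the only acidic proton before the organolithium coupling.

**Cyclohexane fragment (ring B)**

Step 12
Reactants: 17 geraniol
Product: 18 (2R,3R)-2,3-epoxygeraniol
Conditions: Ti(Oi-Pr)4 (5 mol%), D-(−)-diethyl tartrate (7 mol%), t-BuOOH, 4 Å molecular sieves, CH2Cl2, −20 °C
Reagents that add atoms: tert-butyl hydroperoxide, CC(C)(C)OO
Why: Sharpless asymmetric epoxidation; only the allylic-alcohol alkene reacts and the D-tartrate ligand should set the (2R,3R) epoxide that later becomes the ring-B carbinol and quaternary centres.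

Step 13
Reactants: 18 epoxy alcohol
Product: 19 (2S,3R)-2-(iodomethyl)-3-methyl-3-(4-methylpent-3-en-1-yl)oxirane
Conditions: I2, PPh3, imidazole, CH2Cl2, 0 °C
Reagents that add atoms: iodine, II
Why: Appel-type iodination of the primary alcohol under neutral conditions should leave the epoxide intact.

Step 14
Reactants: 19 epoxy iodide; 20 methyl acetoacetate
Product: 21 methyl (6R,7R)-6,7-epoxy-7,11-dimethyl-3-oxododec-10-enoate
Conditions: 20, LDA (2.1 equiv), THF, 0 °C; then 19, 0 °C
Reagents that add atoms: none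
Why: γ-Alkylation of the acetoacetate dianion; SN2 displacement at the primary iodide by the terminal carbanion should be much faster than epoxide opening.

Step 15
Reactants: 21 epoxy β-keto ester
Product: 22 methyl (1R,2R,3R)-3-hydroxy-2-methyl-2-(4-methylpent-3-en-1-yl)-6-oxocyclohexane-1-carboxylate
Conditions: SnCl4 (1.2 equiv), CH2Cl2, −78 to −40 °C; aq. NaHCO3
Reagents that add atoms: none
Why: Lewis-acid epoxide-initiated cyclisation terminated by the β-keto ester enol; anti opening with inversion at the tertiary epoxide carbon through a chair transition state should place the equatorial hydroxyl cis to the axial ring methyl, and the epimerisable ester settles equatorial.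

Step 16
Reactants: 22 cyclic β-keto ester
Product: 24 (3R,4R)-4-hydroxy-3-methyl-2-methylidene-3-(4-methylpent-3-en-1-yl)cyclohexan-1-one, via beta-keto acid 23 (not isolated)
Conditions: LiOH, THF/H2O, rt; then 37% aq. CH2O, Et2NH (cat.), AcOH, 50 °C
Reagents that add atoms: formaldehyde, C=O
Why: Saponification then decarboxylative Mannich methylenation of the β-keto acid should give the α-methylene ketone regiospecifically at the former ester carbon.

Step 17
Reactants: 24 α-methylene ketone
Product: 26 (2R,3R,4R)-4-hydroxy-2-(2-hydroxyethyl)-3-methyl-3-(4-methylpent-3-en-1-yl)cyclohexan-1-one, via silane ketone 25 (not isolated)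
Conditions: (i-PrO)Me2SiCH2MgCl (2.5 equiv), CuI (10 mol%), THF, −78 to −20 °C; then 30% H2O2, KHCO3, MeOH/THF, rt
Reagents that add atoms: [(isopropoxydimethylsilyl)methyl]magnesium chloride, CC(C)O[Si](C)(C)C[Mg]Cl; hydrogen peroxide, OO
Why: Copper-catalysed conjugate addition of a hydroxymethyl-anion equivalent then Tamao oxidation; axial protonation of the enolate (or equilibration) should give the equatorial two-carbon chain cis to the ring methyl.

Step 18
Reactants: 26 keto diol
Product: 27 (1S,2R,3R,4R)-2-(2-hydroxyethyl)-1,3-dimethyl-3-(4-methylpent-3-en-1-yl)cyclohexane-1,4-diol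
Conditions: MeLi (4 equiv), Et2O, −78 to 0 °C
Reagents that add atoms: methyllithium, [Li]C
Why: 1,2-Addition of methyllithium; equatorial attack, away from the axial ring methyl, should give the axial tertiary alcohol cis to the side chain.

Step 19
Reactants: 27 triol
Product: 28 (1S,2R,3R,4R)-2-(2-iodoethyl)-1,3-dimethyl-3-(4-methylpent-3-en-1-yl)cyclohexane-1,4-diol
Conditions: I2, PPh3, imidazole, CH2Cl2, 0 °C
Reagents that add atoms: iodine, II
Why: Appel-type iodination should be selective for the primary alcohol over the hindered secondary and tertiary ones.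

Step 20
Reactants: 28 iodo diol
Product: 29 bis(triethylsilyl) ether of 28
Conditions: Et3SiOTf (2.5 equiv), 2,6-lutidine, CH2Cl2, −78 to 0 °C
Reagents that add atoms: triethylsilyl trifluoromethanesulfonate, CC[Si](CC)(CC)OS(=O)(=O)C(F)(F)F
Why: Silyl triflate silylation masks both hydroxyls before halogen–lithium exchange.

**Union and end game**

Step 21
Reactants: 29 bis-silylated iodide; 16 silylated vinylogous ester
Product: 32 coupled enone triol, via alkyllithium 30 (not isolated), via carbonyl adduct 31 (not isolated)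
Conditions: 29, t-BuLi (2.1 equiv), Et2O, −78 °C; then 16, −78 to 0 °C; then 1 N HCl, THF, rt
Reagents that add atoms: none
Why: Stork–Danheiser sequence; iodine–lithium exchange, 1,2-addition to the vinylogous ester carbonyl and acid-mediated transposition with loss of methanol should give the tetrasubstituted enone, with the silyl ethers cleaved in the same acid treatment.

Step 22
Reactants: 32 enone triol
Product: 33 (R)-epoxide of 32
Conditions: D-fructose-derived Shi ketone (0.3 equiv), KHSO5 (Oxone), K2CO3, n-Bu4NHSO4, MeCN/dimethoxymethane/aq. buffer (pH 10.5), 0 °C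
Reagents that add atoms: potassium peroxymonosulfate, [K+].[O-]S(=O)(=O)OO
Why: Shi asymmetric epoxidation; the chiral dioxirane should epoxidise only the electron-rich trisubstituted alkene and set the (R) configuration at its CH carbon by reagent control.

Step 23
Reactants: 33 epoxy triol
Product: 34 oxepane alcohol
Conditions: (±)-camphor-10-sulfonic acid (10 mol%), CH2Cl2, −20 to 0 °C
Reagents that add atoms: none
Why: Protonation of the 2,2-dimethyl-3-alkyloxirane lengthens its tertiary C–O bond, and the equatorial secondary hydroxyl of ring B attacks that CMe2 carbon from the backside, so the epoxide oxygen stays on the CH carbon as the free secondary alcohol. The closest known reaction type is the acid-catalysed endo-selective hydroxy-epoxide cyclisation at a gem-dimethyl epoxide terminus (Markovnikov epoxide opening) used for terpenoid cyclic ethers. The oxepane closes in the 7-endo-tet mode and is trans-fused to the cyclohexane, because the nucleophilic oxygen and the chain on the quaternary carbon are both equatorial. No stereocentre is created: the CH–O carbon keeps the (R) configuration from the Shi epoxidation since its C–O bond is never broken, and the attacked carbon bears two methyls. The step needs 7-endo attack to beat 6-exo attack at the secondary epoxide carbon; tertiary-carbocation character at the CMe2 carbon under catalytic acid in a non-nucleophilic solvent at low temperature should secure this. The two tertiary alcohols are hindered and geometrically remote, and the enone is inert to catalytic acid.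

Step 24
Reactants: 34 oxepane alcohol
Product: 35 oxepane acetate enone
Conditions: Ac2O, pyridine, rt
Reagents that add atoms: acetic anhydride, CC(=O)OC(C)=O
Why: Acylation of the only secondary alcohol; the two tertiary alcohols should not react without an acyl-transfer catalyst.

Step 25
Reactants: 35 acetate enone
Product: 36 target compound
Conditions: (S)-2-methyl-CBS-oxazaborolidine (0.5 equiv), catecholborane, toluene, −78 °C; MeOH
Reagents that add atoms: none
Why: Corey–Bakshi–Shibata reduction; with the alkenyl side as the large group the (S)-oxazaborolidine should deliver hydride to give the (R)-allylic alcohol by reagent control, and the acetate is inert to catecholborane at −78 °C.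

**Compound list**

1 | (S)-(+)-linalool, (3S)-3,7-dimethylocta-1,6-dien-3-ol | CC(C)=CCC[C@](C)(O)C=C | starting material
2 | (1S)-1-methylcyclopent-2-en-1-ol | C[C@@]1(O)C=CCC1 | intermediate
3 | (1S)-1-methylcyclopent-2-en-1-yl 2-methylpropanoate | CC(C)C(=O)O[C@]1(C)C=CCC1 | intermediate
4 | trimethylsilyl ketene acetal of 3 | CC(C)=C(O[Si](C)(C)C)O[C@]1(C)C=CCC1 | intermediate
5 | trimethylsilyl 2-methyl-2-[(1R)-3-methylcyclopent-2-en-1-yl]propanoate | C[Si](C)(C)OC(=O)C(C)(C)[C@H]1C=C(C)CC1 | intermediate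
6 | 2-methyl-2-[(1R)-3-methylcyclopent-2-en-1-yl]propanoic acid | OC(=O)C(C)(C)[C@H]1C=C(C)CC1 | intermediate
7 | 2-methyl-2-[(1R)-3-methylcyclopent-2-en-1-yl]pentan-3-one | CCC(=O)C(C)(C)[C@H]1C=C(C)CC1 | intermediate
8 | 2-[(1R,4R)-4-hydroxy-3-methylcyclopent-2-en-1-yl]-2-methylpentan-3-one (OH trans to the side chain) | CCC(=O)C(C)(C)[C@H]1C=C(C)[C@H](O)C1 | intermediate
9 | (4R)-2-methyl-4-(2-methyl-3-oxopentan-2-yl)cyclopent-2-en-1-one | CCC(=O)C(C)(C)[C@H]1C=C(C)C(=O)C1 | intermediate
10 | 2-[(1R,4S)-4-hydroxy-3-methylcyclopent-2-en-1-yl]-2-methylpentan-3-one (OH cis to the side chain) | CCC(=O)C(C)(C)[C@H]1C=C(C)[C@@H](O)C1 | intermediate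
11 | 1-ethoxyvinyl ether of 10 (mixed ketene acetal) | CCC(=O)C(C)(C)[C@H]1C=C(C)[C@@H](OC(=C)OCC)C1 | intermediate
12 | ethyl 2-[(1R,5R)-2-methyl-5-(2-methyl-3-oxopentan-2-yl)cyclopent-2-en-1-yl]acetate | CCC(=O)C(C)(C)[C@@H]1CC=C(C)[C@@H]1CC(=O)OCC | intermediate
13 | ethyl 2-[(1R,2R,5R)-2-hydroxy-2-methyl-5-(2-methyl-3-oxopentan-2-yl)cyclopentyl]acetate | CCC(=O)C(C)(C)[C@@H]1CC[C@@](C)(O)[C@@H]1CC(=O)OCC | intermediate
14 | (1R,3aR,8aR)-1-hydroxy-1,4,4,6-tetramethyl-2,3,3a,4,8,8a-hexahydroazulene-5,7(1H,6H)-dione (cis-fused; C-6 epimers and enol) | O=C1C(C)C(=O)C[C@@H]2[C@@H](CC[C@@]2(C)O)C1(C)C | intermediate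
15 | (1R,3aR,8aR)-1-hydroxy-7-methoxy-1,4,4,6-tetramethyl-2,3,3a,4,8,8a-hexahydroazulen-5(1H)-one | O=C1C(C)=C(OC)C[C@@H]2[C@@H](CC[C@@]2(C)O)C1(C)C | intermediate
16 | (1R,3aR,8aR)-7-methoxy-1,4,4,6-tetramethyl-1-(triethylsilyloxy)-2,3,3a,4,8,8a-hexahydroazulen-5(1H)-one | O=C1C(C)=C(OC)C[C@@H]2[C@@H](CC[C@@]2(C)O[Si](CC)(CC)CC)C1(C)C | intermediate
17 | geraniol | CC(C)=CCC/C(C)=C/CO | starting material
18 | (2R,3R)-2,3-epoxygeraniol | OC[C@H]1O[C@]1(C)CCC=C(C)C | intermediate
19 | (2S,3R)-2-(iodomethyl)-3-methyl-3-(4-methylpent-3-en-1-yl)oxirane | IC[C@H]1O[C@]1(C)CCC=C(C)C | intermediate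
20 | methyl acetoacetate | COC(=O)CC(C)=O | starting material
21 | methyl (6R,7R)-6,7-epoxy-7,11-dimethyl-3-oxododec-10-enoate | COC(=O)CC(=O)CC[C@H]1O[C@]1(C)CCC=C(C)C | intermediate
22 | methyl (1R,2R,3R)-3-hydroxy-2-methyl-2-(4-methylpent-3-en-1-yl)-6-oxocyclohexane-1-carboxylate | CC(C)=CCC[C@]1(C)[C@@H](C(=O)OC)C(=O)CC[C@H]1O | intermediate
23 | (1R,2R,3R)-3-hydroxy-2-methyl-2-(4-methylpent-3-en-1-yl)-6-oxocyclohexane-1-carboxylic acid | CC(C)=CCC[C@]1(C)[C@@H](C(=O)O)C(=O)CC[C@H]1O | intermediate
24 | (3R,4R)-4-hydroxy-3-methyl-2-methylidene-3-(4-methylpent-3-en-1-yl)cyclohexan-1-one | CC(C)=CCC[C@]1(C)C(=C)C(=O)CC[C@H]1O | intermediate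
25 | (2R,3R,4R)-4-hydroxy-2-{2-[isopropoxy(dimethyl)silyl]ethyl}-3-methyl-3-(4-methylpent-3-en-1-yl)cyclohexan-1-one | CC(C)=CCC[C@]1(C)[C@@H](CC[Si](C)(C)OC(C)C)C(=O)CC[C@H]1O | intermediate
26 | (2R,3R,4R)-4-hydroxy-2-(2-hydroxyethyl)-3-methyl-3-(4-methylpent-3-en-1-yl)cyclohexan-1-one | CC(C)=CCC[C@]1(C)[C@@H](CCO)C(=O)CC[C@H]1O | intermediate
27 | (1S,2R,3R,4R)-2-(2-hydroxyethyl)-1,3-dimethyl-3-(4-methylpent-3-en-1-yl)cyclohexane-1,4-diol | CC(C)=CCC[C@]1(C)[C@@H](CCO)[C@@](C)(O)CC[C@H]1O | intermediate
28 | (1S,2R,3R,4R)-2-(2-iodoethyl)-1,3-dimethyl-3-(4-methylpent-3-en-1-yl)cyclohexane-1,4-diol | CC(C)=CCC[C@]1(C)[C@@H](CCI)[C@@](C)(O)CC[C@H]1O | intermediate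
29 | 1,4-bis(triethylsilyl) ether of 28 | CC(C)=CCC[C@]1(C)[C@@H](CCI)[C@@](C)(O[Si](CC)(CC)CC)CC[C@H]1O[Si](CC)(CC)CC | intermediate
30 | primary alkyllithium from 29 (lithium in place of iodine) | CC(C)=CCC[C@]1(C)[C@@H](CC[Li])[C@@](C)(O[Si](CC)(CC)CC)CC[C@H]1O[Si](CC)(CC)CC | intermediate
31 | tertiary alcohol from 1,2-addition of 30 to the ketone of 16 (new carbinol centre unassigned) | CC(C)=CCC[C@]1(C)[C@@H](CCC2(O)C(C)=C(OC)C[C@@H]3[C@@H](CC[C@@]3(C)O[Si](CC)(CC)CC)C2(C)C)[C@@](C)(O[Si](CC)(CC)CC)CC[C@H]1O[Si](CC)(CC)CC | intermediate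
32 | (1R,3aR,8aR)-5-{2-[(1R,2S,5R,6R)-2,5-dihydroxy-2,6-dimethyl-6-(4-methylpent-3-en-1-yl)cyclohexyl]ethyl}-1-hydroxy-1,4,4,6-tetramethyl-2,3,3a,4,8,8a-hexahydroazulen-7(1H)-one | CC(C)=CCC[C@]1(C)[C@@H](CCC2=C(C)C(=O)C[C@@H]3[C@@H](CC[C@@]3(C)O)C2(C)C)[C@@](C)(O)CC[C@H]1O | intermediate
33 | analogue of 32 with the side-chain alkene as the (2R)-3,3-dimethyloxiran-2-yl epoxide | CC1(C)O[C@@H]1CC[C@]2(C)[C@@H](CCC3=C(C)C(=O)C[C@@H]4[C@@H](CC[C@@]4(C)O)C3(C)C)[C@@](C)(O)CC[C@H]2O | intermediate
34 | (1R,3aR,8aR)-5-{2-[(3R,5aR,6R,7S,9aR)-3,7-dihydroxy-2,2,5a,7-tetramethyldecahydro-1-benzoxepin-6-yl]ethyl}-1-hydroxy-1,4,4,6-tetramethyl-2,3,3a,4,8,8a-hexahydroazulen-7(1H)-one | O[C@@H]1CC[C@]2(C)[C@@H](CCC3=C(C)C(=O)C[C@@H]4[C@@H](CC[C@@]4(C)O)C3(C)C)[C@@](C)(O)CC[C@H]2OC1(C)C | intermediate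
35 | (3R,5aR,6R,7S,9aR)-7-hydroxy-6-{2-[(1R,3aR,8aR)-1-hydroxy-1,4,4,6-tetramethyl-7-oxo-1,2,3,3a,4,7,8,8a-octahydroazulen-5-yl]ethyl}-2,2,5a,7-tetramethyldecahydro-1-benzoxepin-3-yl acetate | CC(=O)O[C@@H]1CC[C@]2(C)[C@@H](CCC3=C(C)C(=O)C[C@@H]4[C@@H](CC[C@@]4(C)O)C3(C)C)[C@@](C)(O)CC[C@H]2OC1(C)C | intermediate
36 | (3R,5aR,6R,7S,9aR)-6-{2-[(1R,3aR,7R,8aR)-1,7-dihydroxy-1,4,4,6-tetramethyl-1,2,3,3a,4,7,8,8a-octahydroazulen-5-yl]ethyl}-7-hydroxy-2,2,5a,7-tetramethyldecahydro-1-benzoxepin-3-yl acetate (CNP0157376.1) | CC(=O)O[C@@H]1CC[C@]2(C)[C@@H](CCC3=C(C)[C@H](O)C[C@@H]4[C@@H](CC[C@@]4(C)O)C3(C)C)[C@@](C)(O)CC[C@H]2OC1(C)C | target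

**Step count**

Total: 25 steps. Longest linear sequence: 16 steps (steps 1–11, then 21–25). The ring-B branch (steps 12–20) is 9 steps.

**Steps most likely to fail**

1. Step 23 (key step). The hydroxyl may attack the secondary epoxide carbon (6-exo closure), or the activated epoxide may rearrange by hydride shift, so that the oxepane is not the main product. The fallback replaces the endo epoxide opening by an exo alkoxymercuration. It sets out from 33: diethylaluminium 2,2,6,6-tetramethylpiperidide (toluene, 0 °C) isomerises the epoxide by syn elimination on a methyl group, with the carbinol configuration retained, to the isopropenyl carbinol F1. Hg(OCOCF3)2 in THF at 0 °C should then close the ring by 7-exo-trig Markovnikov attack of the ring-B hydroxyl on the isopropenyl carbon, giving the organomercurial F2. NaBH4/NaOH removes mercury and the route is rejoined at 34.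

2. Step 21. Deprotonation of 16 at its γ-CH2, or reversal of the addition at the hindered carbonyl next to the CMe2 carbon, may return both fragments. The fallback replaces carbonyl addition by cross-coupling and sets out from 16 and 29. KHMDS and PhNTf2 (THF, −78 °C) convert 16 into the dienyl triflate F3; t-BuLi then ZnCl2 convert 29 into the alkylzinc chloride F4. Negishi coupling with Pd(dppf)Cl2 (THF, 50 °C) gives the dienyl methyl ether F5, and 1 N HCl in THF hydrolyses the enol ether and the silyl ethers, rejoining the route at 32.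

3. Step 15. Ring closure through the ketone oxygen (O-alkylation) or pinacol-type rearrangement of the Lewis-acid-bound epoxide may outrun C-alkylation. The fallback uses a preformed carbon nucleophile and sets out from 21: t-BuMe2SiOTf/Et3N (CH2Cl2, −78 °C) gives the (Z)-silyl enol ether F6. Mukaiyama-type cyclisation with catalytic Me3SiOTf and 2,6-di-tert-butyl-4-methylpyridine (CH2Cl2, −78 °C), followed by Bu4NF/AcOH, rejoins the route at 22.

Further compounds
F1 | step 23 | (1R,3aR,8aR)-5-{2-[(1R,2S,5R,6R)-2,5-dihydroxy-6-[(3R)-3-hydroxy-4-methylpent-4-en-1-yl]-2,6-dimethylcyclohexyl]ethyl}-1-hydroxy-1,4,4,6-tetramethyl-2,3,3a,4,8,8a-hexahydroazulen-7(1H)-one | C=C(C)[C@H](O)CC[C@]1(C)[C@@H](CCC2=C(C)C(=O)C[C@@H]3[C@@H](CC[C@@]3(C)O)C2(C)C)[C@@](C)(O)CC[C@H]1O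
F2 | step 23 | analogue of 34 in which one methyl on the ether CMe2 carbon is CH2HgOCOCF3 (that carbon unassigned) | O[C@@H]1CC[C@]2(C)[C@@H](CCC3=C(C)C(=O)C[C@@H]4[C@@H](CC[C@@]4(C)O)C3(C)C)[C@@](C)(O)CC[C@H]2OC1(C)C[Hg]OC(=O)C(F)(F)F
F3 | step 21 | (1R,3aR,8aS)-7-methoxy-1,4,4,6-tetramethyl-1-(triethylsilyloxy)-1,2,3,3a,4,8a-hexahydroazulen-5-yl trifluoromethanesulfonate | FC(F)(F)S(=O)(=O)OC1=C(C)C(OC)=C[C@@H]2[C@@H](CC[C@@]2(C)O[Si](CC)(CC)CC)C1(C)C
F4 | step 21 | alkylzinc chloride from 29 (ZnCl in place of iodine) | CC(C)=CCC[C@]1(C)[C@@H](CC[Zn]Cl)[C@@](C)(O[Si](CC)(CC)CC)CC[C@H]1O[Si](CC)(CC)CC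
F5 | step 21 | tris(triethylsilyl)-protected coupled dienyl methyl ether (methyl enol ether of 32) | CC(C)=CCC[C@]1(C)[C@@H](CCC2=C(C)C(OC)=C[C@@H]3[C@@H](CC[C@@]3(C)O[Si](CC)(CC)CC)C2(C)C)[C@@](C)(O[Si](CC)(CC)CC)CC[C@H]1O[Si](CC)(CC)CC
F6 | step 15 | methyl (2Z,6R,7R)-3-(tert-butyldimethylsilyloxy)-6,7-epoxy-7,11-dimethyldodeca-2,10-dienoate | COC(=O)/C=C(\O[Si](C)(C)C(C)(C)C)CC[C@H]1O[C@]1(C)CCC=C(C)C
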